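The target is cut at the methylene bridge into a chromene acylphloroglucinol and an (R)-acetyl-geranyl-methyl trione, united last through a C8 Mannich base. The route rests on building the pyran ring by annulation of an aryne with 3-methylbut-2-enal, which in one operation makes the C8a–O1, C4a–C4 and O1–C2 bonds. It exploits the ortho relationship, on the fully substituted benzene ring, of the ring oxygen O1 (on C8a, para to the C6 butyryl group) and the vinylic carbon C4 (on C4a, flanked by the C5 oxygen): silyl and triflate positions, not phenol differentiation, fix the ring fusion. The precursor is a butyryl-substituted, bis-MOM-protected ortho-silylaryl triflate.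

Key step: step 7

Assumption: both triketone rings are written in the enol tautomer of the target SMILES and the descriptor R refers to that drawing; the R enantiomer collected in step 12 is to be identified by its chiroptical data against calculation (or by X-ray of a derivative) before it is carried on.

Step 1
Reactants: 1 1-(2,4,6-trihydroxyphenyl)butan-1-one
Product: 2 1-[4-(benzyloxy)-2,6-dihydroxyphenyl]butan-1-one
Conditions: BnBr (1.0 equiv), K2CO3 (1.1 equiv), acetone, rt
Reagents that add atoms: benzyl bromide, BrCc1ccccc1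
Why: Williamson etherification under weak base should take the 4-OH, which is the most acidic and least hindered hydroxyl and is not tied up in the hydrogen bond to the ketone.

Step 2
Reactants: 2 1-[4-(benzyloxy)-2,6-dihydroxyphenyl]butan-1-one
Product: 3 1-[4-(benzyloxy)-2,6-bis(methoxymethoxy)phenyl]butan-1-one
Conditions: NaH (2.3 equiv), MOMCl (2.6 equiv), DMF, 0 °C to rt
Reagents that add atoms: chloromethyl methyl ether, COCCl
Why: NaH breaks both ortho phenols and the phenoxides are O-alkylated (Williamson type) to MOM acetals, which withstand organolithium and fluoride and leave later under mild acid.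

Step 3
Reactants: 3 1-[4-(benzyloxy)-2,6-bis(methoxymethoxy)phenyl]butan-1-one
Product: 4 1-[4-hydroxy-2,6-bis(methoxymethoxy)phenyl]butan-1-one
Conditions: H2 (1 atm), Pd/C (10 wt% Pd), EtOAc, rt
Reagents that add atoms: none
Why: Catalytic hydrogenolysis cleaves only the benzyl ether, since the MOM acetals and the hindered aryl ketone are inert under neutral conditions.

Step 4
Reactants: 4 1-[4-hydroxy-2,6-bis(methoxymethoxy)phenyl]butan-1-one
Product: 5 1-[3-bromo-4-hydroxy-2,6-bis(methoxymethoxy)phenyl]butan-1-one
Conditions: NBS (1.0 equiv), CH2Cl2, −78 to 0 °C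
Reagents that add atoms: N-bromosuccinimide, O=C1CCC(=O)N1Br
Why: Electrophilic aromatic bromination ortho to the free phenol gives one monobromide because C3 and C5 are equivalent, and one equivalent at low temperature limits dibromination.

Step 5
Reactants: 5 1-[3-bromo-4-hydroxy-2,6-bis(methoxymethoxy)phenyl]butan-1-one
Product: 6 {[(1Z)-1-{3-bromo-2,6-bis(methoxymethoxy)-4-[(trimethylsilyl)oxy]phenyl}but-1-en-1-yl]oxy}(trimethyl)silane
Conditions: LiN(SiMe3)2 (2.2 equiv), THF, −78 °C; Me3SiCl (2.5 equiv), −78 °C to rt; evaporation, pentane, filtration, no aqueous work-up, used crude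
Reagents that add atoms: chlorotrimethylsilane, C[Si](C)(C)Cl
Why: Deprotonation of the phenol and of the ketone α-CH2 (kinetic Z enolate) followed by O-silylation gives the aryl silyl ether needed for the silyl shift and masks the ketone as a silyl enol ether that is inert to butyllithium at low temperature.

Step 6
Reactants: 6 {[(1Z)-1-{3-bromo-2,6-bis(methoxymethoxy)-4-[(trimethylsilyl)oxy]phenyl}but-1-en-1-yl]oxy}(trimethyl)silane
Product: 10 1-[2,6-bis(methoxymethoxy)-4-(trifluoromethanesulfonyloxy)-3-(trimethylsilyl)phenyl]butan-1-one, via aryllithium 7 (not isolated), via lithium phenoxide 8 (not isolated), via enol ether triflate 9 (not isolated)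
Conditions: n-BuLi (1.1 equiv), THF, −78 to −20 °C; PhNTf2 (1.3 equiv), −78 °C to rt; then 0.5 M aq. HCl, THF, 0 °C
Reagents that add atoms: N-phenylbis(trifluoromethanesulfonimide), O=S(=O)(N(c1ccccc1)S(=O)(=O)C(F)(F)F)C(F)(F)F
Why: Bromine–lithium exchange gives 7, whose carbanion takes the neighbouring O-silyl group in an anionic 1,3 O→C shift (retro-Brook rearrangement) to phenoxide 8, which is triflated to 9, and brief dilute acid then hydrolyses only the silyl enol ether back to the ketone.

Step 7
Reactants: 10 1-[2,6-bis(methoxymethoxy)-4-(trifluoromethanesulfonyloxy)-3-(trimethylsilyl)phenyl]butan-1-one; 11 3-methylbut-2-enal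
Product: 15 1-[5,7-bis(methoxymethoxy)-2,2-dimethyl-2H-chromen-6-yl]butan-1-one, via aryne 12 (not isolated), via benzoxete 13 (not isolated), via ortho-quinone methide 14 (not isolated)
Conditions: CsF (3 equiv), 11 (5 equiv), MeCN, rt to 50 °C
Reagents that add atoms: none
Why: Fluoride attacks silicon and triflate leaves to give aryne 12; the carbonyl oxygen of 11 adds to the aryne carbon remote from the flanking OMOM group (old C4, para to the butyryl group), because the developing aryl anion then lies at old C3 where the adjacent C–O bond stabilises it inductively, and this anion closes on the activated carbonyl carbon to benzoxete 13 (stepwise formal [2+2] insertion into C=O). Strain-driven 4π electrocyclic opening of 13 gives ortho-quinone methide 14, and a thermal disrotatory oxa-6π electrocyclisation of its 1-oxatriene closes the six-membered pyran ring by forming the O1–C2 bond. The closest known reaction type is the insertion of arynes into the carbonyl group of α,β-unsaturated aldehydes to give 2H-chromenes. No stereocentre arises, since C2 carries two methyl groups. The step needs regioselectivity (oxygen to the carbon para to butyryl, carbon to the one beside OMOM), secured by the alkoxy group next to the triple bond, and chemoselectivity for C=O over the enal C=C and over a second aryne, favoured by excess aldehyde and the slow release of aryne from sparingly soluble CsF.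

Step 8
Reactants: 15 1-[5,7-bis(methoxymethoxy)-2,2-dimethyl-2H-chromen-6-yl]butan-1-one
Product: 16 1-(5,7-dihydroxy-2,2-dimethyl-2H-chromen-6-yl)butan-1-one
Conditions: 2 M aq. HCl, MeOH, 40 °C
Reagents that add atoms: none
Why: Acid-catalysed acetal solvolysis removes both MOM groups as dimethoxymethane, while the 2,2-dimethyl-2H-chromene and the ketone tolerate dilute methanolic acid.

Step 9
Reactants: 16 1-(5,7-dihydroxy-2,2-dimethyl-2H-chromen-6-yl)butan-1-one
Product: 17 1-{8-[(dimethylamino)methyl]-5,7-dihydroxy-2,2-dimethyl-2H-chromen-6-yl}butan-1-one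
Conditions: aq. CH2O (37%, 1.2 equiv) premixed with aq. Me2NH (40%, 1.5 equiv), EtOH, 0 °C to rt
Reagents that add atoms: formaldehyde, C=O; dimethylamine, CNC
Why: Phenolic Mannich reaction at C8, the only unsubstituted carbon of the benzene ring and activated by O1 and the C5 and C7 hydroxyls, with the premixed amine suppressing methylene-bridged dimer formation.

Step 10
Reactants: 18 1-(2,4,6-trihydroxyphenyl)ethan-1-one; 19 geranyl bromide, (2E)-1-bromo-3,7-dimethylocta-2,6-diene
Product: 20 1-{3-[(2E)-3,7-dimethylocta-2,6-dien-1-yl]-2,4,6-trihydroxyphenyl}ethan-1-one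
Conditions: K2CO3 (1.5 equiv), 19 (1.0 equiv), acetone, reflux
Reagents that add atoms: none
Why: C-alkylation of the ambident phloroglucinolate at one of its two equivalent free ring carbons proceeds by SN2 at the primary allylic bromide, which keeps the E geometry.

Step 11
Reactants: 20 1-{3-[(2E)-3,7-dimethylocta-2,6-dien-1-yl]-2,4,6-trihydroxyphenyl}ethan-1-one
Product: 21 rac-2-acetyl-4-[(2E)-3,7-dimethylocta-2,6-dien-1-yl]-3,5-dihydroxy-4-methylcyclohexa-2,5-dien-1-one
Conditions: NaOMe (3 equiv), MeI (1.1 equiv), MeOH, 0 °C to rt; the more acidic trione separated from aromatic by-products by bicarbonate extraction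
Reagents that add atoms: iodomethane, CI
Why: Alkylative dearomatisation by C-methylation of the phloroglucinolate in protic solvent should favour the already alkylated, more nucleophilic ring carbon (the preference that gives gem-dimethyl acylfilicinic acids), forming the quaternary centre as a racemate.

Step 12
Reactants: 21 rac-2-acetyl-4-[(2E)-3,7-dimethylocta-2,6-dien-1-yl]-3,5-dihydroxy-4-methylcyclohexa-2,5-dien-1-one
Product: 22 (4R)-2-acetyl-4-[(2E)-3,7-dimethylocta-2,6-dien-1-yl]-3,5-dihydroxy-4-methylcyclohexa-2,5-dien-1-one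
Conditions: preparative HPLC, amylose tris(3,5-dimethylphenylcarbamate) stationary phase, hexane/i-PrOH/CF3CO2H (0.1%), rt
Reagents that add atoms: none
Why: Resolution of the racemate by chromatography on a chiral stationary phase selects the R enantiomer without changing any bond, and the quaternary carbon cannot epimerise afterwards.

Step 13
Reactants: 17 1-{8-[(dimethylamino)methyl]-5,7-dihydroxy-2,2-dimethyl-2H-chromen-6-yl}butan-1-one; 22 (4R)-2-acetyl-4-[(2E)-3,7-dimethylocta-2,6-dien-1-yl]-3,5-dihydroxy-4-methylcyclohexa-2,5-dien-1-one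
Product: 24 1-[8-({(3R)-5-acetyl-3-[(2E)-3,7-dimethylocta-2,6-dien-1-yl]-2,4-dihydroxy-3-methyl-6-oxocyclohexa-1,4-dien-1-yl}methyl)-5,7-dihydroxy-2,2-dimethyl-2H-chromen-6-yl]butan-1-one, via chromene ortho-quinone methide 23 (not isolated)
Conditions: 17 (1.1 equiv), 1,4-dioxane, 90 °C, N2
Reagents that add atoms: none
Why: Thermal loss of dimethylamine from the Mannich base, helped by protonation of the amine by the acidic trione, gives ortho-quinone methide 23, which is captured at its exocyclic CH2 by C6 of the trione enol (Michael addition) without touching the quaternary stereocentre or creating a new one.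

Compound list
1 | 1-(2,4,6-trihydroxyphenyl)butan-1-one | CCCC(=O)c1c(O)cc(O)cc1O | starting material
2 | 1-[4-(benzyloxy)-2,6-dihydroxyphenyl]butan-1-one | CCCC(=O)c1c(O)cc(OCc2ccccc2)cc1O | intermediate
3 | 1-[4-(benzyloxy)-2,6-bis(methoxymethoxy)phenyl]butan-1-one | CCCC(=O)c1c(OCOC)cc(OCc2ccccc2)cc1OCOC | intermediate
4 | 1-[4-hydroxy-2,6-bis(methoxymethoxy)phenyl]butan-1-one | CCCC(=O)c1c(OCOC)cc(O)cc1OCOC | intermediate
5 | 1-[3-bromo-4-hydroxy-2,6-bis(methoxymethoxy)phenyl]butan-1-one | CCCC(=O)c1c(OCOC)c(Br)c(O)cc1OCOC | intermediate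
6 | {[(1Z)-1-{3-bromo-2,6-bis(methoxymethoxy)-4-[(trimethylsilyl)oxy]phenyl}but-1-en-1-yl]oxy}(trimethyl)silane (aryl silyl ether and Z silyl enol ether of 5) | CC/C=C(\O[Si](C)(C)C)c1c(OCOC)c(Br)c(O[Si](C)(C)C)cc1OCOC | intermediate
7 | aryllithium: compound 6 with lithium in place of bromine (not isolated) | CC/C=C(\O[Si](C)(C)C)c1c(OCOC)c([Li])c(O[Si](C)(C)C)cc1OCOC | intermediate
8 | lithium 3,5-bis(methoxymethoxy)-2-(trimethylsilyl)-4-[(1Z)-1-(trimethylsilyloxy)but-1-en-1-yl]phenoxide (not isolated) | CC/C=C(\O[Si](C)(C)C)c1c(OCOC)c([Si](C)(C)C)c([O-])cc1OCOC.[Li+] | intermediate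
9 | 3,5-bis(methoxymethoxy)-2-(trimethylsilyl)-4-[(1Z)-1-(trimethylsilyloxy)but-1-en-1-yl]phenyl trifluoromethanesulfonate (not isolated) | CC/C=C(\O[Si](C)(C)C)c1c(OCOC)c([Si](C)(C)C)c(OS(=O)(=O)C(F)(F)F)cc1OCOC | intermediate
10 | 1-[2,6-bis(methoxymethoxy)-4-(trifluoromethanesulfonyloxy)-3-(trimethylsilyl)phenyl]butan-1-one | CCCC(=O)c1c(OCOC)c([Si](C)(C)C)c(OS(=O)(=O)C(F)(F)F)cc1OCOC | intermediate
11 | 3-methylbut-2-enal | CC(C)=CC=O | starting material
12 | aryne, 1-[3,4-didehydro-2,6-bis(methoxymethoxy)phenyl]butan-1-one, triple bond between old C3 and C4 (not isolated) | CCCC(=O)C1=C(OCOC)C#CC=C1OCOC | intermediate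
13 | benzoxete: four-membered O–CH(CH=CMe2) ring fused across old C3–C4 of the butyryl bis-MOM benzene, oxygen on C4 (para to butyryl), CH on C3, racemic (not isolated) | CCCC(=O)c1c(OCOC)c2C(C=C(C)C)Oc2cc1OCOC | intermediate
14 | ortho-quinone methide, 4-butanoyl-3,5-bis(methoxymethoxy)-2-(3-methylbut-2-en-1-ylidene)cyclohexa-3,5-dien-1-one (not isolated) | CCCC(=O)C1=C(OCOC)C(=CC=C(C)C)C(=O)C=C1OCOC | intermediate
15 | 1-[5,7-bis(methoxymethoxy)-2,2-dimethyl-2H-chromen-6-yl]butan-1-one | CCCC(=O)c1c(OCOC)c2C=CC(C)(C)Oc2cc1OCOC | intermediate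
16 | 1-(5,7-dihydroxy-2,2-dimethyl-2H-chromen-6-yl)butan-1-one | CCCC(=O)c1c(O)c2C=CC(C)(C)Oc2cc1O | intermediate
17 | 1-{8-[(dimethylamino)methyl]-5,7-dihydroxy-2,2-dimethyl-2H-chromen-6-yl}butan-1-one | CCCC(=O)c1c(O)c2C=CC(C)(C)Oc2c(CN(C)C)c1O | intermediate
18 | 1-(2,4,6-trihydroxyphenyl)ethan-1-one | CC(=O)c1c(O)cc(O)cc1O | starting material
19 | geranyl bromide, (2E)-1-bromo-3,7-dimethylocta-2,6-diene | BrC/C=C(\C)CCC=C(C)C | starting material
20 | 1-{3-[(2E)-3,7-dimethylocta-2,6-dien-1-yl]-2,4,6-trihydroxyphenyl}ethan-1-one | CC(=O)c1c(O)cc(O)c(C/C=C(\C)CCC=C(C)C)c1O | intermediate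
21 | rac-2-acetyl-4-[(2E)-3,7-dimethylocta-2,6-dien-1-yl]-3,5-dihydroxy-4-methylcyclohexa-2,5-dien-1-one | CC(=O)C1=C(O)C(C)(C/C=C(\C)CCC=C(C)C)C(O)=CC1=O | intermediate
22 | (4R)-2-acetyl-4-[(2E)-3,7-dimethylocta-2,6-dien-1-yl]-3,5-dihydroxy-4-methylcyclohexa-2,5-dien-1-one | CC(=O)C1=C(O)[C@](C)(C/C=C(\C)CCC=C(C)C)C(O)=CC1=O | intermediate
23 | chromene ortho-quinone methide, 6-butanoyl-5-hydroxy-2,2-dimethyl-8-methylidene-2H-chromen-7(8H)-one (not isolated) | CCCC(=O)C1=C(O)C2=C(OC(C)(C)C=C2)C(=C)C1=O | intermediate
24 | 1-[8-({(3R)-5-acetyl-3-[(2E)-3,7-dimethylocta-2,6-dien-1-yl]-2,4-dihydroxy-3-methyl-6-oxocyclohexa-1,4-dien-1-yl}methyl)-5,7-dihydroxy-2,2-dimethyl-2H-chromen-6-yl]butan-1-one | CCCC(=O)c1c(O)c2c(c(CC3=C(O)[C@@](C)(C/C=C(\C)CCC=C(C)C)C(O)=C(C(C)=O)C3=O)c1O)OC(C)(C)C=C2 | target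

Total step count: 13. Longest linear sequence: 10 steps (steps 1 to 9, then step 13); the trione branch (steps 10 to 12) joins at step 13.

Steps most likely to fail

Step 7 (key step). The aryne may be consumed before it meets the carbonyl group (addition of fluoride or solvent, ene reaction or [2+2] at the enal C=C), the quinone methide may be intercepted by a second aryne, or the regiocontrol of oxygen attack may erode. The fallback is a phenol–enal condensation that needs no aryne. It sets out from phenol 4 and aldehyde 11: ethylenediammonium diacetate (cat.), toluene, reflux should condense the aldehyde at C3, the carbon ortho to the only free hydroxyl, lose water to the same ortho-quinone methide 14 and close by the same 6π electrocyclisation. It comes back to the route at 15, before step 8. Because O4 is the only free oxygen in 4, the ring fusion stays unambiguous. New compounds on this way: none F0.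

Step 6. Butyllithium may strip the enol silyl group and then attack or enolise the freed ketone, the silyl shift may stall so that the aryllithium is merely protonated on work-up, or triflation of the hindered phenoxide may stay incomplete. The fallback masks the ketone by temporary reduction instead of as an enol ether. It sets out from 5: NaBH4, MeOH, 0 °C should give the racemic carbinol 1-[3-bromo-4-hydroxy-2,6-bis(methoxymethoxy)phenyl]butan-1-ol F1, which is kept away from acid because it is a para-hydroxybenzyl alcohol. HN(SiMe3)2, 80 °C converts it into its bis(trimethylsilyl) ether F2. n-BuLi, THF, −78 °C, then Tf2O should give, by the same bromine–lithium exchange and silyl shift, the silyl ether triflate F3, whose carbinol silyl ether is cleaved on dilute acid work-up to 4-(1-hydroxybutyl)-3,5-bis(methoxymethoxy)-2-(trimethylsilyl)phenyl trifluoromethanesulfonate F4. Dess–Martin oxidation (CH2Cl2, NaHCO3, rt) restores the ketone and comes back to the route at 10.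

Step 11. Methylation may go to the unsubstituted ring carbon C5 with re-aromatisation, to oxygen, or a second time onto the product. The fallback blocks the free ring carbon before the dearomatising alkylation and brings in the geranyl group last. It sets out from geranyl bromide 19 and purchased 1-(2,4,6-trihydroxy-3-methylphenyl)ethan-1-one F5. NBS, MeCN, 0 °C should brominate the only free ring carbon to 1-(3-bromo-2,4,6-trihydroxy-5-methylphenyl)ethan-1-one F6. NaOMe, MeOH, 19, 0 °C to rt should then alkylate the methyl-bearing carbon, the only ring carbon left without halogen or acyl group, to racemic 2-acetyl-6-bromo-4-[(2E)-3,7-dimethylocta-2,6-dien-1-yl]-3,5-dihydroxy-4-methylcyclohexa-2,5-dien-1-one F7. Zn, AcOH, rt removes the bromine and comes back to the route at 21, before the resolution of step 12.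

Further compounds
F0 | step 7 | none | none
F1 | step 6 | 1-[3-bromo-4-hydroxy-2,6-bis(methoxymethoxy)phenyl]butan-1-ol (racemic) | CCCC(O)c1c(OCOC)c(Br)c(O)cc1OCOC
F2 | step 6 | {1-[3-bromo-2,6-bis(methoxymethoxy)-4-(trimethylsilyloxy)phenyl]butoxy}(trimethyl)silane (racemic) | CCCC(O[Si](C)(C)C)c1c(OCOC)c(Br)c(O[Si](C)(C)C)cc1OCOC
F3 | step 6 | 3,5-bis(methoxymethoxy)-2-(trimethylsilyl)-4-[1-(trimethylsilyloxy)butyl]phenyl trifluoromethanesulfonate (racemic) | CCCC(O[Si](C)(C)C)c1c(OCOC)c([Si](C)(C)C)c(OS(=O)(=O)C(F)(F)F)cc1OCOC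
F4 | step 6 | 4-(1-hydroxybutyl)-3,5-bis(methoxymethoxy)-2-(trimethylsilyl)phenyl trifluoromethanesulfonate (racemic) | CCCC(O)c1c(OCOC)c([Si](C)(C)C)c(OS(=O)(=O)C(F)(F)F)cc1OCOC
F5 | step 11 | 1-(2,4,6-trihydroxy-3-methylphenyl)ethan-1-one (purchased) | CC(=O)c1c(O)cc(O)c(C)c1O
F6 | step 11 | 1-(3-bromo-2,4,6-trihydroxy-5-methylphenyl)ethan-1-one | CC(=O)c1c(O)c(Br)c(O)c(C)c1O
F7 | step 11 | rac-2-acetyl-6-bromo-4-[(2E)-3,7-dimethylocta-2,6-dien-1-yl]-3,5-dihydroxy-4-methylcyclohexa-2,5-dien-1-one | CC(=O)C1=C(O)C(C)(C/C=C(\C)CCC=C(C)C)C(O)=C(Br)C1=O
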